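**Retrosynthetic overview**

- The strategy rests on ring D (the salicylic acid ring, numbered C1 = carboxyl carbon). It carries the carboxyl at C1, the hydroxyl at C2 and the CH2CH2 bridge at C6 on three neighbouring carbons, so C1 and C6 are treated as the two carbons of an aryne polarised by the C2 oxygen.
- Key disconnection: the C6–CH2 and C1–CO2H bonds are made in one pot from 2-iodo-5-methoxy-3-(methoxymethoxy)phenyl triflate, a 2-arylethylmagnesium bromide carrying rings A, B and C, and CO2.
- The aryne precursor comes from 5-methoxyresorcinol: bis-acetal, lithiation–iodination between the acetals, cleavage of one acetal, triflation.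
- The nucleophile is built by Horner–Wadsworth–Emmons olefination and diimide reduction (A–B bridge), SNAr with 4-fluorobenzaldehyde (B–O–C ether), then methylenation, hydroboration, bromination and magnesium insertion.
- No ring is formed: all four benzene rings are purchased. The end game is acetal cleavage and hydrogenolysis.

Key step: step 13

Remark: rings are labelled A (4-hydroxyphenyl), B (methoxy-bearing 1,3,5-trisubstituted ring), C (para-phenylene of the diaryl ether) and D (salicylic acid ring); the target has no stereocentre.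

**Step 1**
Reactants: 1 5-methoxyresorcinol
Product: 2 1-methoxy-3,5-bis(methoxymethoxy)benzene
Conditions: MOMCl (2.5 equiv), iPr2NEt (3 equiv), CH2Cl2, 0 °C → rt
Reagents that add atoms: chloromethyl methyl ether, COCCl
Why: Double O-alkylation of the phenols with the reactive chloromethyl ether (Williamson-type) installs two acetals that later serve as ortho-directing groups.

**Step 2**
Reactants: 2 1-methoxy-3,5-bis(methoxymethoxy)benzene
Product: 4 2-iodo-5-methoxy-1,3-bis(methoxymethoxy)benzene, via aryllithium 3 (not isolated)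
Conditions: n-BuLi (1.2 equiv), THF, 0 °C; then I2, −78 °C → rt
Reagents that add atoms: iodine, II; n-butyllithium, [Li]CCCC (lithium of 3)
Why: Directed ortho-metalation should occur at the carbon flanked by the two methoxymethoxy groups, the strongest cooperative directing pair on the ring, and the aryllithium is then iodinated by I2.

**Step 3**
Reactants: 4 2-iodo-5-methoxy-1,3-bis(methoxymethoxy)benzene
Product: 5 2-iodo-5-methoxy-3-(methoxymethoxy)phenol
Conditions: HCl (cat.), MeOH, rt, stopped at partial conversion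
Reagents that add atoms: none
Why: Acid-catalysed acetal methanolysis halted early frees one of the two equivalent phenols, and the separated diol (re-protected as in step 1) and unchanged 4 are recycled so that the statistical split costs material only temporarily.

**Step 4**
Reactants: 5 2-iodo-5-methoxy-3-(methoxymethoxy)phenol
Product: 6 2-iodo-5-methoxy-3-(methoxymethoxy)phenyl trifluoromethanesulfonate
Conditions: Tf2O, pyridine, CH2Cl2, 0 °C
Reagents that add atoms: trifluoromethanesulfonic anhydride, O=S(=O)(OS(=O)(=O)C(F)(F)F)C(F)(F)F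
Why: O-Sulfonylation of the phenol with triflic anhydride in pyridine-buffered medium is routine and leaves the acetal and the aryl iodide untouched.

**Step 5**
Reactants: 7 4-(benzyloxy)benzyl chloride
Product: 8 diethyl [4-(benzyloxy)benzyl]phosphonate
Conditions: P(OEt)3 (neat), n-Bu4NI (cat.), 140 °C
Reagents that add atoms: triethyl phosphite, CCOP(OCC)OCC
Why: Michaelis–Arbuzov reaction of the benzylic chloride with triethyl phosphite, driven by loss of chloroethane, gives the phosphonate without affecting the benzyl ether.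

**Step 6**
Reactants: 8 diethyl [4-(benzyloxy)benzyl]phosphonate; 9 3-hydroxy-5-methoxybenzaldehyde
Product: 10 (E)-3-{2-[4-(benzyloxy)phenyl]ethenyl}-5-methoxyphenol
Conditions: KOtBu (2.5 equiv), DMF, 0 °C → rt; NH4Cl (aq) work-up
Reagents that add atoms: none
Why: Horner–Wadsworth–Emmons olefination with the benzylic phosphonate carbanion should give the E-stilbene, the extra base holding the phenol as its phenoxide, which sits meta to the formyl group and so does not deactivate it by conjugation.

**Step 7**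
Reactants: 10 (E)-3-{2-[4-(benzyloxy)phenyl]ethenyl}-5-methoxyphenol
Product: 11 3-{2-[4-(benzyloxy)phenyl]ethyl}-5-methoxyphenol
Conditions: TsNHNH2 (excess), NaOAc, THF/H2O, reflux
Reagents that add atoms: none
Why: Diimide generated in situ transfers H2 to the stilbene double bond by concerted syn addition and, unlike hydrogenation over palladium, cannot hydrogenolyse the benzyl ether.

**Step 8**
Reactants: 11 3-{2-[4-(benzyloxy)phenyl]ethyl}-5-methoxyphenol; 12 4-fluorobenzaldehyde
Product: 13 4-(3-{2-[4-(benzyloxy)phenyl]ethyl}-5-methoxyphenoxy)benzaldehyde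
Conditions: K2CO3, DMF, 120 °C
Reagents that add atoms: none
Why: Nucleophilic aromatic substitution of the fluoride para to the formyl group by the phenoxide forms the diaryl ether between rings B and C.

**Step 9**
Reactants: 13 4-(3-{2-[4-(benzyloxy)phenyl]ethyl}-5-methoxyphenoxy)benzaldehyde
Product: 14 1-{2-[4-(benzyloxy)phenyl]ethyl}-3-(4-ethenylphenoxy)-5-methoxybenzene
Conditions: Ph3PCH3Br, KOtBu, THF, 0 °C → rt
Reagents that add atoms: methyltriphenylphosphonium bromide, C[P+](c1ccccc1)(c1ccccc1)c1ccccc1.[Br-]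
Why: Wittig methylenation of the non-enolisable aryl aldehyde gives the styrene.

**Step 10**
Reactants: 14 1-{2-[4-(benzyloxy)phenyl]ethyl}-3-(4-ethenylphenoxy)-5-methoxybenzene
Product: 16 2-[4-(3-{2-[4-(benzyloxy)phenyl]ethyl}-5-methoxyphenoxy)phenyl]ethanol, via alkylborane 15 (not isolated)
Conditions: 9-BBN, THF, 0 °C → rt; then NaOH (aq), H2O2, 0 °C → rt
Reagents that add atoms: 9-borabicyclo[3.3.1]nonane, B1C2CCCC1CCC2 (boron of 15); hydrogen peroxide, OO (hydroxyl oxygen of 16)
Why: Hydroboration of the styrene with the bulky 9-BBN places boron on the terminal carbon (anti-Markovnikov), and alkaline peroxide oxidation then gives the primary alcohol with all ethers unaffected.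

**Step 11**
Reactants: 16 2-[4-(3-{2-[4-(benzyloxy)phenyl]ethyl}-5-methoxyphenoxy)phenyl]ethanol
Product: 17 1-{2-[4-(benzyloxy)phenyl]ethyl}-3-[4-(2-bromoethyl)phenoxy]-5-methoxybenzene
Conditions: CBr4, PPh3, CH2Cl2, 0 °C
Reagents that add atoms: carbon tetrabromide, BrC(Br)(Br)Br
Why: Appel bromination converts the primary alcohol into the bromide under neutral conditions compatible with the benzyl and aryl ethers.

**Step 12**
Reactants: 17 1-{2-[4-(benzyloxy)phenyl]ethyl}-3-[4-(2-bromoethyl)phenoxy]-5-methoxybenzene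
Product: 18 {2-[4-(3-{2-[4-(benzyloxy)phenyl]ethyl}-5-methoxyphenoxy)phenyl]ethyl}magnesium bromide (THF solution, titrated and used directly)
Conditions: Mg turnings (activated with BrCH2CH2Br), THF, 40 °C
Reagents that add atoms: magnesium, [Mg]
Why: Magnesium insertion into the primary alkyl bromide gives a 2-arylethyl Grignard reagent, and the substrate carries only ether functions, which are inert to it.

**Step 13**
Reactants: 6 2-iodo-5-methoxy-3-(methoxymethoxy)phenyl trifluoromethanesulfonate; 18 {2-[4-(3-{2-[4-(benzyloxy)phenyl]ethyl}-5-methoxyphenoxy)phenyl]ethyl}magnesium bromide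
Product: 22 6-{2-[4-(3-{2-[4-(benzyloxy)phenyl]ethyl}-5-methoxyphenoxy)phenyl]ethyl}-4-methoxy-2-(methoxymethoxy)benzoic acid, via magnesiated triflate 19 (not isolated), via aryne 20 (not isolated), via arylmagnesium 21 (not isolated)
Conditions: 6 and 18 (1.3 equiv), THF, −78 °C; iPrMgCl·LiCl (1.05 equiv) added dropwise, −78 → −20 °C; then CO2 (gas), −40 °C → rt; cold dilute HCl to pH 3
Reagents that add atoms: carbon dioxide, O=C=O; isopropylmagnesium chloride–lithium chloride, CC(C)[Mg]Cl.[Li+].[Cl-] (magnesium of 19)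
Why: iPrMgCl·LiCl, added last and slowly, undergoes fast iodine–magnesium exchange with the electron-poor aryl iodide 6, and the ortho-magnesiated aryl triflate 19 loses triflate at once to give aryne 20, whose two reactive carbons are ring-D C1 and C6. The primary alkylmagnesium 18, present in excess from the outset, adds to the aryne (carbomagnesiation) and the resulting arylmagnesium 21 is carboxylated by CO2; the closest known reaction type is the three-component coupling of an aryne from a 2-haloaryl sulfonate with a Grignard nucleophile and an electrophile. No ring is closed and no stereocentre is created. The step needs addition at C6 only: the methoxymethoxy group next to the triple bond distorts the aryne inductively so that the carbon remote from oxygen is the more electrophilic and also the less hindered, and magnesium ends up at C1 beside the oxygen, where induction and chelation stabilise it. It also needs 18 and not the exchange reagent to be the nucleophile, which the order of addition secures because each portion of iPrMgCl·LiCl is spent in the exchange before the aryne it releases appears; any exchange effected by 18 itself costs only part of its excess.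

**Step 14**
Reactants: 22 6-{2-[4-(3-{2-[4-(benzyloxy)phenyl]ethyl}-5-methoxyphenoxy)phenyl]ethyl}-4-methoxy-2-(methoxymethoxy)benzoic acid
Product: 23 6-{2-[4-(3-{2-[4-(benzyloxy)phenyl]ethyl}-5-methoxyphenoxy)phenyl]ethyl}-2-hydroxy-4-methoxybenzoic acid
Conditions: HCl (cat.), MeOH/THF, rt
Reagents that add atoms: none
Why: Acid-catalysed acetal methanolysis removes the methoxymethyl group as dimethoxymethane, while the hindered 2,6-disubstituted acid should neither esterify nor decarboxylate at room temperature.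

**Step 15**
Reactants: 23 6-{2-[4-(3-{2-[4-(benzyloxy)phenyl]ethyl}-5-methoxyphenoxy)phenyl]ethyl}-2-hydroxy-4-methoxybenzoic acid
Product: 24 2-hydroxy-6-{2-[4-(3-[2-(4-hydroxyphenyl)ethyl]-5-methoxyphenoxy)phenyl]ethyl}-4-methoxybenzoic acid (CNP0188714.0)
Conditions: H2 (1 atm), Pd/C, EtOAc/MeOH, rt
Reagents that add atoms: none
Why: Hydrogenolysis of the benzyl aryl ether over Pd/C frees the ring A phenol without affecting the diaryl ether, the methyl ethers or the carboxylic acid.

**Compound list**

1 | 5-methoxyresorcinol | COc1cc(O)cc(O)c1 | starting material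
2 | 1-methoxy-3,5-bis(methoxymethoxy)benzene | COCOc1cc(OC)cc(OCOC)c1 | intermediate
3 | [4-methoxy-2,6-bis(methoxymethoxy)phenyl]lithium | [Li]c1c(OCOC)cc(OC)cc1OCOC | intermediate
4 | 2-iodo-5-methoxy-1,3-bis(methoxymethoxy)benzene | COCOc1cc(OC)cc(OCOC)c1I | intermediate
5 | 2-iodo-5-methoxy-3-(methoxymethoxy)phenol | COCOc1cc(OC)cc(O)c1I | intermediate
6 | 2-iodo-5-methoxy-3-(methoxymethoxy)phenyl trifluoromethanesulfonate | COCOc1cc(OC)cc(OS(=O)(=O)C(F)(F)F)c1I | intermediate
7 | 4-(benzyloxy)benzyl chloride | ClCc1ccc(OCc2ccccc2)cc1 | starting material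
8 | diethyl [4-(benzyloxy)benzyl]phosphonate | CCOP(=O)(Cc1ccc(OCc2ccccc2)cc1)OCC | intermediate
9 | 3-hydroxy-5-methoxybenzaldehyde | COc1cc(O)cc(C=O)c1 | starting material
10 | (E)-3-{2-[4-(benzyloxy)phenyl]ethenyl}-5-methoxyphenol | COc1cc(O)cc(/C=C/c2ccc(OCc3ccccc3)cc2)c1 | intermediate
11 | 3-{2-[4-(benzyloxy)phenyl]ethyl}-5-methoxyphenol | COc1cc(O)cc(CCc2ccc(OCc3ccccc3)cc2)c1 | intermediate
12 | 4-fluorobenzaldehyde | O=Cc1ccc(F)cc1 | starting material
13 | 4-(3-{2-[4-(benzyloxy)phenyl]ethyl}-5-methoxyphenoxy)benzaldehyde | COc1cc(CCc2ccc(OCc3ccccc3)cc2)cc(Oc2ccc(C=O)cc2)c1 | intermediate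
14 | 1-{2-[4-(benzyloxy)phenyl]ethyl}-3-(4-ethenylphenoxy)-5-methoxybenzene | COc1cc(CCc2ccc(OCc3ccccc3)cc2)cc(Oc2ccc(C=C)cc2)c1 | intermediate
15 | 9-{2-[4-(3-{2-[4-(benzyloxy)phenyl]ethyl}-5-methoxyphenoxy)phenyl]ethyl}-9-borabicyclo[3.3.1]nonane | COc1cc(CCc2ccc(OCc3ccccc3)cc2)cc(Oc2ccc(CCB3C4CCCC3CCC4)cc2)c1 | intermediate
16 | 2-[4-(3-{2-[4-(benzyloxy)phenyl]ethyl}-5-methoxyphenoxy)phenyl]ethanol | COc1cc(CCc2ccc(OCc3ccccc3)cc2)cc(Oc2ccc(CCO)cc2)c1 | intermediate
17 | 1-{2-[4-(benzyloxy)phenyl]ethyl}-3-[4-(2-bromoethyl)phenoxy]-5-methoxybenzene | COc1cc(CCc2ccc(OCc3ccccc3)cc2)cc(Oc2ccc(CCBr)cc2)c1 | intermediate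
18 | {2-[4-(3-{2-[4-(benzyloxy)phenyl]ethyl}-5-methoxyphenoxy)phenyl]ethyl}magnesium bromide | Br[Mg]CCc1ccc(Oc2cc(OC)cc(CCc3ccc(OCc4ccccc4)cc3)c2)cc1 | intermediate
19 | chloro[4-methoxy-2-(methoxymethoxy)-6-(trifluoromethanesulfonyloxy)phenyl]magnesium | COCOc1cc(OC)cc(OS(=O)(=O)C(F)(F)F)c1[Mg]Cl | intermediate
20 | 5-methoxy-3-(methoxymethoxy)benzyne (1,2-didehydro-5-methoxy-3-(methoxymethoxy)benzene) | COCOC1=CC(OC)=CC#C1 | intermediate
21 | bromo[2-{2-[4-(3-{2-[4-(benzyloxy)phenyl]ethyl}-5-methoxyphenoxy)phenyl]ethyl}-4-methoxy-6-(methoxymethoxy)phenyl]magnesium | COCOc1cc(OC)cc(CCc2ccc(Oc3cc(OC)cc(CCc4ccc(OCc5ccccc5)cc4)c3)cc2)c1[Mg]Br | intermediate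
22 | 6-{2-[4-(3-{2-[4-(benzyloxy)phenyl]ethyl}-5-methoxyphenoxy)phenyl]ethyl}-4-methoxy-2-(methoxymethoxy)benzoic acid | COCOc1cc(OC)cc(CCc2ccc(Oc3cc(OC)cc(CCc4ccc(OCc5ccccc5)cc4)c3)cc2)c1C(=O)O | intermediate
23 | 6-{2-[4-(3-{2-[4-(benzyloxy)phenyl]ethyl}-5-methoxyphenoxy)phenyl]ethyl}-2-hydroxy-4-methoxybenzoic acid | COc1cc(O)c(C(=O)O)c(CCc2ccc(Oc3cc(OC)cc(CCc4ccc(OCc5ccccc5)cc4)c3)cc2)c1 | intermediate
24 | 2-hydroxy-6-{2-[4-(3-[2-(4-hydroxyphenyl)ethyl]-5-methoxyphenoxy)phenyl]ethyl}-4-methoxybenzoic acid | COc1cc(CCc2ccc(O)cc2)cc(Oc2ccc(CCc3cc(OC)cc(O)c3C(=O)O)cc2)c1 | target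

**Step count**

Total steps: 15. Longest linear sequence: 11 steps (steps 5 to 15, from 7 to 24); the aryne precursor branch (steps 1 to 4) joins at step 13.

**Steps most likely to fail**

1. Step 13. The short-lived aryne may be intercepted by arylmagnesium species or by the exchange reagent before the alkylmagnesium adds. Chelation of the incoming reagent by the acetal oxygen may erode the distal regioselectivity. Surplus alkylmagnesium is also carboxylated and burdens purification. The fallback sets out from styrene 14 and comes back to the route at 23. Commercial 2,4,6-trihydroxybenzoic acid would be condensed with acetone (trifluoroacetic acid, trifluoroacetic anhydride) to 5,7-dihydroxy-2,2-dimethyl-4H-1,3-benzodioxin-4-one F1. The non-chelated 7-hydroxyl would be methylated (MeI, K2CO3, acetone) to give 5-hydroxy-7-methoxy-2,2-dimethyl-4H-1,3-benzodioxin-4-one F2. Triflation (Tf2O, pyridine) would give 7-methoxy-2,2-dimethyl-4-oxo-4H-1,3-benzodioxin-5-yl trifluoromethanesulfonate F3. Alkylborane 15, generated from 14 as in step 10 but not oxidised, would then be joined to F3 by B-alkyl Suzuki–Miyaura coupling (PdCl2(dppf), K3PO4, THF/DMF/H2O, 60 °C). This gives 5-{2-[4-(3-{2-[4-(benzyloxy)phenyl]ethyl}-5-methoxyphenoxy)phenyl]ethyl}-7-methoxy-2,2-dimethyl-4H-1,3-benzodioxin-4-one F4. Opening of the acetonide with KOH in aqueous THF and acidification would give 23, which enters step 15.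

2. Step 3. Acetal cleavage may not stop after the first group, so that a statistical mixture with much over-cleaved diol results. The fallback sets out from 4 and comes back at 6. Both acetals of 4 would be removed (HCl, MeOH, 40 °C) to give 2-iodo-5-methoxybenzene-1,3-diol F5. Double triflation (Tf2O, pyridine, CH2Cl2) would give 2-iodo-5-methoxy-1,3-phenylene bis(trifluoromethanesulfonate) F6. One sulfonate would then be hydrolysed with Et4NOH (2 equiv, dioxane/H2O, rt) to 3-hydroxy-2-iodo-5-methoxyphenyl trifluoromethanesulfonate F7. This cleavage should be self-limiting, because the aryloxide formed makes the remaining sulfonate a much poorer substrate for hydroxide. Alkylation of F7 (MOMCl, iPr2NEt, CH2Cl2) would deliver 6.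

3. Step 12. Magnesium insertion may start sluggishly on small scale and be accompanied by Wurtz-type homocoupling, leaving a reagent of low and uncertain titre for the key step. The fallback sets out from 17 and comes back at 18. Finkelstein exchange (NaI, acetone, reflux) would give 1-{2-[4-(benzyloxy)phenyl]ethyl}-3-[4-(2-iodoethyl)phenoxy]-5-methoxybenzene F8. Iodine–lithium exchange (t-BuLi, 2 equiv, Et2O/pentane, −78 °C) would give {2-[4-(3-{2-[4-(benzyloxy)phenyl]ethyl}-5-methoxyphenoxy)phenyl]ethyl}lithium F9. Transmetalation with MgBr2·OEt2 at −78 °C would give 18 in solution for step 13.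

**Further compounds**

F1 | step 13 | 5,7-dihydroxy-2,2-dimethyl-4H-1,3-benzodioxin-4-one | CC1(C)OC(=O)c2c(O)cc(O)cc2O1
F2 | step 13 | 5-hydroxy-7-methoxy-2,2-dimethyl-4H-1,3-benzodioxin-4-one | COc1cc(O)c2C(=O)OC(C)(C)Oc2c1
F3 | step 13 | 7-methoxy-2,2-dimethyl-4-oxo-4H-1,3-benzodioxin-5-yl trifluoromethanesulfonate | COc1cc(OS(=O)(=O)C(F)(F)F)c2C(=O)OC(C)(C)Oc2c1
F4 | step 13 | 5-{2-[4-(3-{2-[4-(benzyloxy)phenyl]ethyl}-5-methoxyphenoxy)phenyl]ethyl}-7-methoxy-2,2-dimethyl-4H-1,3-benzodioxin-4-one | COc1cc(CCc2ccc(Oc3cc(OC)cc(CCc4ccc(OCc5ccccc5)cc4)c3)cc2)c2C(=O)OC(C)(C)Oc2c1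
F5 | step 3 | 2-iodo-5-methoxybenzene-1,3-diol | COc1cc(O)c(I)c(O)c1
F6 | step 3 | 2-iodo-5-methoxy-1,3-phenylene bis(trifluoromethanesulfonate) | COc1cc(OS(=O)(=O)C(F)(F)F)c(I)c(OS(=O)(=O)C(F)(F)F)c1
F7 | step 3 | 3-hydroxy-2-iodo-5-methoxyphenyl trifluoromethanesulfonate | COc1cc(O)c(I)c(OS(=O)(=O)C(F)(F)F)c1
F8 | step 12 | 1-{2-[4-(benzyloxy)phenyl]ethyl}-3-[4-(2-iodoethyl)phenoxy]-5-methoxybenzene | COc1cc(CCc2ccc(OCc3ccccc3)cc2)cc(Oc2ccc(CCI)cc2)c1
F9 | step 12 | {2-[4-(3-{2-[4-(benzyloxy)phenyl]ethyl}-5-methoxyphenoxy)phenyl]ethyl}lithium | [Li]CCc1ccc(Oc2cc(OC)cc(CCc3ccc(OCc4ccccc4)cc3)c2)cc1
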